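| flask | starting material | free catalyst | time |
|---|---|---|---|
| spring | 0.250 M | 5.00 × 10⁻⁴ M |  |
| midnight | 0.130 M | 5.00 × 10⁻⁴ M |  |
| dusk | 0.250 M | 2.50 × 10⁻⁴ M |  |
| summer | 0.750 M | 5.00 × 10⁻⁴ M |  |
| winter | 0.250 M | 5.00 × 10⁻⁴ M | 400 min |

| run | time / min | [target] / M |
|---|---|---|
| spring run | 5.7 | 0.0017 |
| spring run | 17 | 0.0082 |
| spring run | 33 | 0.0184 |
| spring run | 53 | 0.0302 |
| spring run | 75 | 0.0478 |
| spring run | 100 | 0.0714 |
| spring run | 130 | 0.1005 |
| spring run | 160 | 0.1298 |
| midnight run | 5.7 | 0.0015 |
| midnight run | 17 | 0.0053 |
| midnight run | 33 | 0.0073 |
| midnight run | 53 | 0.0129 |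
| midnight run | 75 | 0.0211 |
| midnight run | 100 | 0.0271 |
| midnight run | 130 | 0.0375 |
| midnight run | 160 | 0.0484 |
| dusk run | 5.7 | 0.0013 |
| dusk run | 17 | 0.0042 |
| dusk run | 33 | 0.0081 |
| dusk run | 53 | 0.0140 |
| dusk run | 75 | 0.0206 |
| dusk run | 100 | 0.0335 |
| dusk run | 130 | 0.0501 |
| dusk run | 160 | 0.0688 |
| summer run | 5.7 | 0.0088 |
| summer run | 17 | 0.0306 |
| summer run | 33 | 0.0794 |
| summer run | 53 | 0.1802 |
| summer run | 75 | 0.3349 |
| summer run | 100 | 0.5165 |
| summer run | 130 | 0.6578 |
| summer run | 160 | 0.7202 |

(standard deviation of a reading: 8 × 10⁻⁴ M)

- Overall: starting material -> target, with free catalyst as catalyst.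
- Constant volume, constant temperature.
- An order is taken over about fifteen percent of the charge, up and down.

* reaction order in [free catalyst] at the outset, round the charge of the spring run, defined at two percent of the starting material turned into target
* reaction order in [starting material] at the outset, round the charge of the spring run, defined at two percent of the starting material turned into target (one fixed amount of target, the same in the runs compared)
* the midnight run starts with 0.120 M less of starting material than the spring run, and with no target. Compared where both hold the same amount of starting material, once fifteen percent of what the midnight run was charged with has turned into target, is the midnight run faster, slower or alike (within a tenth)?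
* target in the winter run at 400 min, as a share of the starting material charged

- At each reading time we look at what is left, not at what is made. S is the starting material still present, which is the charge minus the target P, and κ is the share of S that turns per minute, read from the logarithm of S between two readings.
- Fastest rung: late in the summer run, with about 0.689 M of target, κ reads 0.0376 min⁻¹, a lifetime of 26.6 min.
- Middle rung: late in the spring run, with 0.115 M of target, κ reads 0.00727 min⁻¹, so S lasts longer there than late in the summer run, about 138 min.
- Slowest rung: up to the first summer reading, with about 0.00440 M of target, κ reads 0.00207 min⁻¹, a lifetime of 483 min.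
- So we take κ = a + gP, a straight line through the summer rungs, with gain g = 0.0520 M⁻¹ min⁻¹ and a = 0.00184 min⁻¹. This is autocatalysis. At the spring rung the line gives 0.00782 min⁻¹, close to the reading, so κ follows target and not charge, and we take the order in starting material as 1.
- The quantity we carry is the crossover P× = a/g, the amount of target at which the target route turns as much as the catalyst route: 0.0354 M.
- The dusk run has half the catalyst of the summer run, and its κ reads 9.98 × 10⁻⁴ min⁻¹ up to 33 min and 0.00327 min⁻¹ over its last two readings. A line through these two dusk readings gives g = 0.0411 M⁻¹ min⁻¹ and a = 8.32 × 10⁻⁴ min⁻¹, so as read, a stands at 0.452 of its summer value and g at 0.790, and we let a follow the catalyst and g not. The order in catalyst is then the catalyst route's share at 0.00500 M of target: 0.876.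
- At equal S the midnight run holds 0.0195 M of target and the spring run 0.120 M more, so we reckon the midnight run slower, at 0.314 of the spring rate.
- In the winter run, κ/S grows steadily at Λ = a + g × charge = 0.0148 min⁻¹. That leaves 2.09% of the charge at 400 min, so we expect 97.9% as target.
- The forecast, finding “no sign of an equilibrium limit”, gives 0.87, 1.02, slower and 97%.
- The flask gives 0.88, 1.0, slower and 97.3%.

    2 free catalyst ⇌ catalyst dimer, settled at all times (1750 M⁻¹)
    free catalyst + starting material → target + free catalyst (8.760 M⁻¹ min⁻¹)
    starting material + target → 2 target (0.04938 M⁻¹ min⁻¹)
    free catalyst + impurity → spent catalyst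

The target route lifts the yield of the winter run: with that step taken away, the winter run reaches 51.4% and not 97.3%. Our crossover reckons that stripped flask as well, since a alone, which is g times P×, gives 52.1%. In the midnight run P× gave 0.314, and the simulated rate ratio is 0.32. Without the target route that ratio becomes 1.0, and the two runs are alike.

The numbers in the tables were computed with constants of no real substance; noise was put on by code.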